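**Retrosynthetic overview**
1. Target 11 ⇒ 10 by one neutral hydrogenolysis that removes four benzyl ethers and one benzyl carbonate.
2. 10 ⇒ 7: the ring B catechol is unmasked from a guaiacol; the 3'-OMe first serves to block C3' and direct coupling to C5'.
3. 7 ⇒ 6 + 3: the C5'–C8'' biaryl bond is made by anodic dehydrogenative cross-coupling, with 6 as the oxidised phenol and 3 as the C8–H nucleophile.
4. 6 ⇐ natural (2S)-homoeriodictyol 4, which supplies the only stereocentre; 3 ⇐ luteolin 1.
5. No ring is built: all six rings are bought in the two flavonoids, and only the inter-flavonoid bond is formed.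

Assumption: natural (2S)-homoeriodictyol 4 is bought enantiopure (ee checked by chiral HPLC before use), and the 5'–8'' biaryl axis, which the target SMILES leaves undefined, is taken as freely rotating.

**Step 1**
Reactants: 1 luteolin; 2 benzyl bromide
Product: 3 5,7,3',4'-tetra-O-benzylluteolin
Conditions: BnBr (6 equiv), K2CO3 (8 equiv), DMF, 80 °C, 16 h
Reagents that add atoms: benzyl bromide, BrCc1ccccc1
Why: Williamson ether synthesis on the four phenoxides, in which the hydrogen-bonded 5-OH reacts last and is driven to completion by excess BnBr and heat; no stereocentre is present.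

**Step 2**
Reactants: 4 (2S)-homoeriodictyol; 5 benzyl chloroformate
Product: 6 (2S)-7-O-benzyloxycarbonylhomoeriodictyol
Conditions: CbzCl (1.05 equiv), iPr2NEt (1.1 equiv), THF, −20 → 0 °C, 1 h; pH 5 buffer quench
Reagents that add atoms: benzyl chloroformate, O=C(Cl)OCc1ccccc1
Why: Chemoselective O-acylation (carbonate formation) of the 7-OH, a vinylogous acid (pKa about 7.5) and the only phenol ionised by the amine, while the chelated 5-OH and the guaiacol 4'-OH stay free; the carbonate lowers the nucleophilicity of ring A for step 3, and C2 is untouched because the base is consumed as its hydrochloride at low temperature.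

**Step 3**
Reactants: 6 (2S)-7-O-benzyloxycarbonylhomoeriodictyol; 3 5,7,3',4'-tetra-O-benzylluteolin
Product: 7 (2S)-7-O-benzyloxycarbonyl-5'-(5,7,3',4'-tetra-O-benzylluteolin-8-yl)homoeriodictyol
Conditions: 3 (3 equiv, excess recovered), undivided cell, boron-doped diamond anode, Pt cathode, Bu3NMe+ MeOSO3− (0.09 M), HFIP/CH2Cl2 4:1, 30 °C, 2.8 mA cm−2, 2.2 F per mol of 6
Reagents that add atoms: none
Why: Proposed new method: anodic dehydrogenative cross-coupling of a flavanone ring B phenol with the C8–H of a flavone, in which the guaiacol-type 4'-OH of 6 has the lowest oxidation potential in the cell (ring A of 6 is a chelated acyl phenol carrying a carbonate, and 3 has only ether oxygens on rings tied to the pyranone) and is oxidised to an HFIP-stabilised phenoxyl radical whose only open coupling site is C5' (C3' carries OMe, C1' the alkyl group); this electrophilic radical adds to the most nucleophilic C–H present, C8 of 3 (para to 5-OBn and ortho to 7-OBn, the position where 5,7-dialkoxyflavones are halogenated), a second electron transfer and loss of two protons rearomatise both rings while the cathode releases H2, and the base-free, weakly acidic medium leaves C2 untouched; the closest known reaction type is the reagent-free anodic phenol–arene cross-coupling on boron-doped diamond in HFIP (4-methylguaiacol with methoxyarenes), which has not been shown on flavonoids or used to join two flavonoid units.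

**Step 4**
Reactants: 7 (2S)-7-O-benzyloxycarbonyl-5'-(5,7,3',4'-tetra-O-benzylluteolin-8-yl)homoeriodictyol; 8 2-iodoxybenzoic acid (IBX)
Product: 10 (2S)-7-O-benzyloxycarbonyl-5'-(5,7,3',4'-tetra-O-benzylluteolin-8-yl)eriodictyol, via ortho-quinone 9 (not isolated)
Conditions: IBX (1.2 equiv), DMF, 0 °C, 45 min; then aq Na2S2O4, EtOAc, 0 °C
Reagents that add atoms: 2-iodoxybenzoic acid (IBX), O=C1OI(=O)(O)c2ccccc12
Why: Hypervalent-iodine oxidative demethylation of a 2-methoxyphenol (IBX ortho-oxygenation), in which the pentavalent iodine binds the 4'-OH and delivers oxygen to the methoxy-bearing ortho carbon (C5' is blocked by the aryl group), methanol is lost to give ortho-quinone 9, and dithionite reduces it at once to the catechol under neutral, cold conditions that leave C2, the benzyl groups and the electron-poor ring A phenol untouched.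

**Step 5**
Reactants: 10 (2S)-7-O-benzyloxycarbonyl-5'-(5,7,3',4'-tetra-O-benzylluteolin-8-yl)eriodictyol
Product: 11 (2S)-eriodictyol-(5'→8'')-luteolin (target CNP0224656.1)
Conditions: H2 (1 atm), Pd/C (10 wt%), THF/MeOH 1:1, rt; Sephadex LH-20 (MeOH)
Reagents that add atoms: none
Why: Heterogeneous catalytic hydrogenolysis of four aryl benzyl ethers and the benzyl carbonate (which loses CO2) under neutral conditions, where the flavone C2=C3 bond and the flavanone ring are not reduced at 1 atm and room temperature, so the (2S) centre bought in 4 arrives unchanged in the target.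

**Compound list**
1 | luteolin, 2-(3,4-dihydroxyphenyl)-5,7-dihydroxy-4H-chromen-4-one | O=c1cc(-c2ccc(O)c(O)c2)oc2cc(O)cc(O)c12 | starting material
2 | benzyl bromide | BrCc1ccccc1 | starting material
3 | 5,7,3',4'-tetra-O-benzylluteolin, 5,7-bis(benzyloxy)-2-[3,4-bis(benzyloxy)phenyl]-4H-chromen-4-one | O=c1cc(-c2ccc(OCc3ccccc3)c(OCc3ccccc3)c2)oc2cc(OCc3ccccc3)cc(OCc3ccccc3)c12 | intermediate
4 | (2S)-homoeriodictyol, (2S)-5,7-dihydroxy-2-(4-hydroxy-3-methoxyphenyl)chroman-4-one | O=C1C[C@@H](c2ccc(O)c(OC)c2)Oc2cc(O)cc(O)c21 | starting material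
5 | benzyl chloroformate | O=C(Cl)OCc1ccccc1 | starting material
6 | (2S)-7-O-benzyloxycarbonylhomoeriodictyol, benzyl (2S)-5-hydroxy-2-(4-hydroxy-3-methoxyphenyl)-4-oxochroman-7-yl carbonate | O=C1C[C@@H](c2ccc(O)c(OC)c2)Oc2cc(OC(=O)OCc3ccccc3)cc(O)c21 | intermediate
7 | (2S)-7-O-benzyloxycarbonyl-5'-(5,7,3',4'-tetra-O-benzylluteolin-8-yl)homoeriodictyol; flavanone with 5-OH, 7-OCbz, ring B carrying 3'-OMe, 4'-OH and at C5' the C8 of the tetrabenzylated flavone | O=C1C[C@@H](c2cc(OC)c(O)c(-c3c(OCc4ccccc4)cc(OCc4ccccc4)c4c(=O)cc(-c5ccc(OCc6ccccc6)c(OCc6ccccc6)c5)oc34)c2)Oc2cc(OC(=O)OCc3ccccc3)cc(O)c21 | intermediate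
8 | 2-iodoxybenzoic acid (IBX), 1-hydroxy-1-oxo-1,2-benziodoxol-3(1H)-one | O=C1OI(=O)(O)c2ccccc12 | starting material
9 | ortho-quinone of 7 (not isolated): ring B is a 3',4'-dioxocyclohexa-1',5'-diene, (2S) | O=C1C[C@@H](C2=CC(=O)C(=O)C(-c3c(OCc4ccccc4)cc(OCc4ccccc4)c4c(=O)cc(-c5ccc(OCc6ccccc6)c(OCc6ccccc6)c5)oc34)=C2)Oc2cc(OC(=O)OCc3ccccc3)cc(O)c21 | intermediate
10 | (2S)-7-O-benzyloxycarbonyl-5'-(5,7,3',4'-tetra-O-benzylluteolin-8-yl)eriodictyol; as 7 but with a free 3',4'-catechol | O=C1C[C@@H](c2cc(O)c(O)c(-c3c(OCc4ccccc4)cc(OCc4ccccc4)c4c(=O)cc(-c5ccc(OCc6ccccc6)c(OCc6ccccc6)c5)oc34)c2)Oc2cc(OC(=O)OCc3ccccc3)cc(O)c21 | intermediate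
11 | (2S)-eriodictyol-(5'→8'')-luteolin, 8-{5-[(2S)-5,7-dihydroxy-4-oxochroman-2-yl]-2,3-dihydroxyphenyl}-2-(3,4-dihydroxyphenyl)-5,7-dihydroxy-4H-chromen-4-one | O=C1C[C@@H](c2cc(O)c(O)c(-c3c(O)cc(O)c4c(=O)cc(-c5ccc(O)c(O)c5)oc34)c2)Oc2cc(O)cc(O)c21 | target

**Step count and risks**
Total steps: 5. Longest linear sequence: 4 steps (4 → 6 → 7 → 10 → 11; the luteolin branch 1 → 3 → 7 → 10 → 11 is equally long).

Steps most likely to fail:

Step 3 (the proposed anodic cross-coupling). The risks are homo-coupling or over-oxidation of 6, attack at C6 instead of C8 of 3, and quinone methide formation through C2–H. The fallback uses known Suzuki–Miyaura chemistry, sets out from 3 and 6, and comes back at 7. Compound 3 is iodinated at C8 (NIS, cat. CF3CO2H, CH2Cl2/MeCN, rt) to give 8-iodo-5,7,3',4'-tetra-O-benzylluteolin F1. Miyaura borylation (B2pin2, PdCl2(dppf), KOAc, dioxane, 80 °C) converts it into 5,7,3',4'-tetra-O-benzylluteolin-8-boronic acid pinacol ester F2. Compound 6 is iodinated ortho to its free 4'-OH (NIS, MeCN, 0 °C) to give (2S)-7-O-benzyloxycarbonyl-5'-iodohomoeriodictyol F3. Coupling of F2 with F3 (Pd(OAc)2, SPhos, CsF, anhydrous dioxane, 60 °C, chosen to spare the carbonate and C2) gives 7.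

Step 4 (oxidative demethylation). The hindered phenol may react slowly, and ortho-quinone 9 may tautomerise through C2–H to a quinone methide, which would destroy the stereocentre, or be attacked by nucleophiles. The fallback sets out from 7 and comes back at 11, moving the ether cleavage to the end and changing it to a Lewis-acid demethylation. Hydrogenolysis of 7 (H2, Pd/C, THF/MeOH, rt) gives (2S)-homoeriodictyol-(5'→8'')-luteolin F4, the 3'-O-methyl ether of the target. Its single guaiacol methyl ether is then cleaved (BBr3, CH2Cl2, −78 → 0 °C, then water) to give 11. The boron chelate across 5-O and the C4 carbonyl withdraws the O1 lone pair and so disfavours opening of the C2–O1 bond; ee is checked by chiral HPLC.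

Step 2 (selective 7-O-acylation). The 4'-OH may compete, or the aryl carbonate may not survive the electrolysis. The fallback sets out from 4 and comes back at 11, omitting the protecting group. Compound 4 is dosed by syringe pump into 5 equiv of 3 in the cell of step 3, so that its own ring A stays dilute; this gives (2S)-5'-(5,7,3',4'-tetra-O-benzylluteolin-8-yl)homoeriodictyol F5. IBX then Na2S2O4, as in step 4, gives through the ortho-quinone of F5 F6 (not isolated) the catechol (2S)-5'-(5,7,3',4'-tetra-O-benzylluteolin-8-yl)eriodictyol F7. Hydrogenolysis (H2, Pd/C) of F7 gives 11.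

**Further compounds**
F1 | step 3 | 8-iodo-5,7,3',4'-tetra-O-benzylluteolin | O=c1cc(-c2ccc(OCc3ccccc3)c(OCc3ccccc3)c2)oc2c(I)c(OCc3ccccc3)cc(OCc3ccccc3)c12
F2 | step 3 | 5,7,3',4'-tetra-O-benzylluteolin-8-boronic acid pinacol ester | O=c1cc(-c2ccc(OCc3ccccc3)c(OCc3ccccc3)c2)oc2c(B3OC(C)(C)C(C)(C)O3)c(OCc3ccccc3)cc(OCc3ccccc3)c12
F3 | step 3 | (2S)-7-O-benzyloxycarbonyl-5'-iodohomoeriodictyol | O=C1C[C@@H](c2cc(I)c(O)c(OC)c2)Oc2cc(OC(=O)OCc3ccccc3)cc(O)c21
F4 | step 4 | (2S)-homoeriodictyol-(5'→8'')-luteolin (3'-O-methyl ether of the target) | O=C1C[C@@H](c2cc(OC)c(O)c(-c3c(O)cc(O)c4c(=O)cc(-c5ccc(O)c(O)c5)oc34)c2)Oc2cc(O)cc(O)c21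
F5 | step 2 | (2S)-5'-(5,7,3',4'-tetra-O-benzylluteolin-8-yl)homoeriodictyol | O=C1C[C@@H](c2cc(OC)c(O)c(-c3c(OCc4ccccc4)cc(OCc4ccccc4)c4c(=O)cc(-c5ccc(OCc6ccccc6)c(OCc6ccccc6)c5)oc34)c2)Oc2cc(O)cc(O)c21
F6 | step 2 | ortho-quinone of F5 (not isolated) | O=C1C[C@@H](C2=CC(=O)C(=O)C(-c3c(OCc4ccccc4)cc(OCc4ccccc4)c4c(=O)cc(-c5ccc(OCc6ccccc6)c(OCc6ccccc6)c5)oc34)=C2)Oc2cc(O)cc(O)c21
F7 | step 2 | (2S)-5'-(5,7,3',4'-tetra-O-benzylluteolin-8-yl)eriodictyol | O=C1C[C@@H](c2cc(O)c(O)c(-c3c(OCc4ccccc4)cc(OCc4ccccc4)c4c(=O)cc(-c5ccc(OCc6ccccc6)c(OCc6ccccc6)c5)oc34)c2)Oc2cc(O)cc(O)c21
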